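**Retrosynthetic overview**
1. Acyl chain C10–C11 (key C–C bond): the carbonyl carbon of octadecanal 1 is made nucleophilic as its N–H hydrazone (from hydrazine 2) and joined to the bromide-bearing carbon of methyl 10-bromodecanoate 3. Hydrazone 4 → diazene 5 → methyl octacosanoate 6 with loss of N2, so the junction is left as plain CH2–CH2.
2. Ester C–O bond (last): 6 + tyrosol 7 → bongardol 8 by acyl transfer to the primary alcohol only, phenol unprotected.
3. Rings: none is formed; the benzene ring is bought with 7. Stereocentres: none.

Assumption: the target SMILES has no stereocentre and no stereogenic double bond, so the compound is achiral and its constitution alone defines the "single enantiomer".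

**Step 1**
Reactants: 1 octadecanal; 2 hydrazine monohydrate; 3 methyl 10-bromodecanoate
Product: 6 methyl octacosanoate, via octadecanal hydrazone 4 (not isolated), via methyl 11-diazenyloctacosanoate 5 (not isolated)
Conditions: 1 (1.5 equiv) added slowly to 2 (1.6 equiv), THF, 0 °C → rt, 1 h, 4 Å MS; then 3 (1.0 equiv), Ni(cod)2 (10 mol %), 4,4'-di-tert-butyl-2,2'-bipyridine (12 mol %), K3PO4 (2 equiv), THF, 60 °C, 24 h, Ar
Reagents that add atoms: none
Why: Proposed new method: the N-unsubstituted hydrazone 4 is a carbonyl-umpolung (alkyl carbanion) equivalent, because its K3PO4-deprotonated, nickel-bound form is nucleophilic at the former aldehyde carbon (R–CH=N–NH(−) ↔ R–CH(−)–N=NH), while zerovalent nickel/bipyridine activates the primary C–Br bond of 3 by halogen abstraction and radical capture, so that C–C reductive elimination gives diazene 5, which loses N2 in a Wolff–Kishner-type step to leave the CH2 of 6 (the transient stereocentre of 5 is racemic and vanishes; 6 is achiral); the closest known reaction type is the nickel-catalysed cross-coupling of aryl aldehyde hydrazones with unactivated alkyl halides, together with ruthenium-catalysed additions of aliphatic aldehyde hydrazones to carbonyls and Michael acceptors, and the new element is an aliphatic hydrazone coupling with an ester-bearing primary bromide.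

**Step 2**
Reactants: 6 methyl octacosanoate; 7 tyrosol (2-(4-hydroxyphenyl)ethanol)
Product: 8 bongardol (2-(4-hydroxyphenyl)ethyl octacosanoate)
Conditions: 7 (3 equiv), Novozym 435 (immobilised Candida antarctica lipase B), toluene/2-methyl-2-butanol 4:1, 5 Å MS, 70 °C, 48 h
Reagents that add atoms: none
Why: Lipase-catalysed transesterification: the enzyme accepts long-chain fatty acid methyl esters as acyl donors and passes the acyl group only to the unhindered primary aliphatic hydroxyl of 7, leaving the phenol free, while the sieves take up methanol and pull the equilibrium to 8; no stereocentre is formed.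

**Compound list**
1 | octadecanal (stearaldehyde) | CCCCCCCCCCCCCCCCCC=O | starting material
2 | hydrazine monohydrate | NN.O | starting material
3 | methyl 10-bromodecanoate | COC(=O)CCCCCCCCCBr | starting material
4 | (E)-octadecanal hydrazone | CCCCCCCCCCCCCCCCC/C=N/N | intermediate
5 | methyl 11-diazenyloctacosanoate (racemic, transient) | CCCCCCCCCCCCCCCCCC(N=N)CCCCCCCCCC(=O)OC | intermediate
6 | methyl octacosanoate | CCCCCCCCCCCCCCCCCCCCCCCCCCCC(=O)OC | intermediate
7 | tyrosol, 2-(4-hydroxyphenyl)ethanol | OCCc1ccc(O)cc1 | starting material
8 | bongardol, 2-(4-hydroxyphenyl)ethyl octacosanoate (achiral) | CCCCCCCCCCCCCCCCCCCCCCCCCCCC(=O)OCCc1ccc(O)cc1 | target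

**Totals**
Total step count: 2. Longest linear sequence: 2 steps (1 → 6 → 8).

**Steps most likely to fail**
The route has only two steps, so the three weakest points are ranked as step 1 (C–C bond-forming event), step 2, and step 1 again (its second, independent failure mode).

1. Step 1, C–C bond formation. An aliphatic, non-benzylic hydrazone may not be transferred to nickel, or may be reduced to octadecane before it couples. The fallback sets out from 1 and comes back at 6: the same polarity reversal is run stoichiometrically through a trityl hydrazone azo anion. Tritylhydrazine F1, made from trityl chloride and excess hydrazine hydrate, is condensed with 1 (EtOH, cat. AcOH, rt) to (E)-octadecanal N-tritylhydrazone F2, a stable solid that can be purified. Deprotonation with LiN(iPr)2 (THF, −78 °C) and C-alkylation with 3 (−78 → 0 °C; the trityl group shields nitrogen) give methyl 11-(trityldiazenyl)octacosanoate F3. F3 is not stored: EtSH is added and the mixture is warmed to rt, where F3 loses N2 and the trityl radical, and the secondary alkyl radical takes a hydrogen atom from the thiol to give 6.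

2. Step 2. The C28 acyl donor may be turned over too slowly by the lipase, or may not stay in solution together with 7. The fallback sets out from 6 and comes back at 8. 6 is saponified (KOH, EtOH/THF, reflux; then HCl) to octacosanoic acid F4, and F4 is condensed with 7 under Mitsunobu conditions (PPh3, DIAD, THF, 0 → 40 °C). Here the alcohol, not the acyl group, is activated: only the primary hydroxyl forms the oxyphosphonium leaving group, and the carboxylate, far more acidic than the phenol, is the nucleophile, so 8 forms without phenol protection.

3. Step 1, N- versus C-attack. The hydrazone nitrogen, and traces of free hydrazine, may be alkylated by 3 or acylated by its ester faster than the nickel cycle turns. The fallback sets out from 1 and comes back at 8, using a nitrogen-free acyl-anion equivalent. 1 and 1,3-propanedithiol (BF3·OEt2, CH2Cl2, 0 °C) give 2-heptadecyl-1,3-dithiane F5. Lithiation (n-BuLi, THF, −30 °C) is followed by alkylation with lithium 10-bromodecanoate F6 (from commercial 10-bromodecanoic acid and LiOH, dried; THF/DMPU, −30 °C → rt); the carboxylate is used because a lithiodithiane would attack a methyl ester. Acidic work-up gives 10-(2-heptadecyl-1,3-dithian-2-yl)decanoic acid F7. Raney Ni (EtOH, reflux) removes the sulfur to give octacosanoic acid F4, which is joined to 7 by the Mitsunobu esterification described under point 2 to reach 8.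

**Further compounds**
F1 | step 1 | tritylhydrazine | NNC(c1ccccc1)(c1ccccc1)c1ccccc1
F2 | step 1 | (E)-octadecanal N-tritylhydrazone | CCCCCCCCCCCCCCCCC/C=N/NC(c1ccccc1)(c1ccccc1)c1ccccc1
F3 | step 1 | methyl 11-[(E)-trityldiazenyl]octacosanoate (racemic) | CCCCCCCCCCCCCCCCCC(/N=N/C(c1ccccc1)(c1ccccc1)c1ccccc1)CCCCCCCCCC(=O)OC
F4 | step 2 | octacosanoic acid | CCCCCCCCCCCCCCCCCCCCCCCCCCCC(=O)O
F5 | step 1 | 2-heptadecyl-1,3-dithiane | CCCCCCCCCCCCCCCCCC1SCCCS1
F6 | step 1 | lithium 10-bromodecanoate | [Li+].[O-]C(=O)CCCCCCCCCBr
F7 | step 1 | 10-(2-heptadecyl-1,3-dithian-2-yl)decanoic acid | CCCCCCCCCCCCCCCCCC1(CCCCCCCCCC(=O)O)SCCCS1
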